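## Retrosynthetic overview
1. The last step is global desilylation. The oxirane is the only ring in the target and is formed in the penultimate step, by C9‑OH‑directed, A(1,3)‑controlled epoxidation of a (10Z)‑allylic alcohol.
2. The C8–C9 bond comes from an anti‑selective boron aldol between the (E)‑enol borinate of a C1–C8 ketone and a C9–C15 (2Z,5Z)‑dienal. This sets C8 and C9 and leaves only the C9‑OH free.
3. The C1–C8 ketone comes from an Evans syn crotonate aldol that forms C5–C6. The imide C=O becomes the C6‑CH2OH, the α‑vinyl group becomes C7(=O)–C8 by Wacker oxidation, and the C8‑CH2OH carbon comes from formaldehyde. C3=O is carried as a dioxolane.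
4. The C9–C15 dienal comes from (R)‑Roche ester (C12), a Z‑Wittig reaction (C13=C14) and a Still–Gennari olefination (C10=C11).

Numbering: C1 is the CH3 of the ethyl ketone and C15 is the propenyl CH3. C6′ and C8′ are the two hydroxymethyl carbons.

Assumption 1: I take the SMILES literally. It encodes 5S,6S,8R,9S,10R,11S,12S,13Z, with C9 and C12 cis on the oxirane, so the epoxide must come from a (10Z)‑trisubstituted alkene. An E‑selective olefination would give the trans‑oxirane, which is not the structure given.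

Assumption 2: The open diketone as drawn is the target. Once deprotected it equilibrates with its C3 hemiketal (through C6′‑OH), and I do not try to suppress this.

## Route

### C9–C15 dienal

**Step 1**
Reactants: 1 methyl (2R)-3-hydroxy-2-methylpropanoate ((R)-Roche ester)
Product: 2 methyl (2R)-2-methyl-3-(triethylsilyloxy)propanoate
Conditions: TESCl, imidazole, CH2Cl2, 0 °C
Reagents that add atoms: chlorotriethylsilane, CC[Si](CC)(CC)Cl
Why: Silyl ether protection; the chiral‑pool stereocentre (future C12) is untouched, and TES is chosen because it can later be oxidised directly to the aldehyde.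

**Step 2**
Reactants: 2
Product: 3 (2R)-2-methyl-3-(triethylsilyloxy)propanal
Conditions: DIBAL‑H (1.05 equiv), CH2Cl2, −78 °C; Rochelle salt
Reagents that add atoms: none
Why: Partial ester reduction; the tetrahedral aluminium hemiacetal survives at −78 °C, so reduction stops at the aldehyde without epimerisation.

**Step 3**
Reactants: 3; 4 ethyltriphenylphosphonium bromide
Product: 5 triethyl{[(2S,3Z)-2-methylpent-3-en-1-yl]oxy}silane
Conditions: 4, NaHMDS, THF, 0 °C; then 3, −78 °C → rt
Reagents that add atoms: 4, CC[P+](c1ccccc1)(c1ccccc1)c1ccccc1.[Br-]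
Why: Salt‑free Wittig reaction of a non‑stabilised ylide gives the 13Z alkene (≥95:5) under kinetic control; the descriptor changes from R to S only because the CIP priorities change.

**Step 4**
Reactants: 5
Product: 6 (2S,3Z)-2-methylpent-3-enal
Conditions: (COCl)2, DMSO, CH2Cl2, −78 → −40 °C; i‑Pr2NEt, −78 → 0 °C; used at once as a solution
Reagents that add atoms: none
Why: Swern conditions cleave and oxidise a primary TES ether in one operation, which avoids the volatile alcohol; cold, short handling limits epimerisation or conjugation of the β,γ‑unsaturated aldehyde.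

**Step 5**
Reactants: 6; 7 ethyl 2-[bis(2,2,2-trifluoroethoxy)phosphoryl]propanoate
Product: 8 ethyl (2Z,4S,5Z)-2,4-dimethylhepta-2,5-dienoate
Conditions: 7, KHMDS, 18‑crown‑6, THF, −78 °C; then 6
Reagents that add atoms: 7, CCOC(=O)C(C)P(=O)(OCC(F)(F)F)OCC(F)(F)F
Why: Still–Gennari olefination; fast, irreversible collapse of the electron‑poor phosphonate adduct gives the Z‑trisubstituted enoate (C9 cis to C12), and the weakly basic anion spares C12.

**Step 6**
Reactants: 8
Product: 9 (2Z,4S,5Z)-2,4-dimethylhepta-2,5-dien-1-ol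
Conditions: DIBAL‑H (2.3 equiv), CH2Cl2, −78 °C
Reagents that add atoms: none
Why: 1,2‑Reduction of the enoate; both alkene geometries are retained.

**Step 7**
Reactants: 9
Product: 10 (2Z,4S,5Z)-2,4-dimethylhepta-2,5-dienal
Conditions: Dess–Martin periodinane, NaHCO3, CH2Cl2, 0 °C, dark; used directly
Reagents that add atoms: none
Why: Buffered Dess–Martin oxidation is neutral and fast, which minimises Z→E isomerisation of the enal.

### C1–C8 ketone

**Step 8**
Reactants: 11 methyl 3-oxopentanoate; 12 ethane-1,2-diol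
Product: 13 methyl (2-ethyl-1,3-dioxolan-2-yl)acetate
Conditions: p‑TsOH (cat.), toluene, Dean–Stark, reflux
Reagents that add atoms: 12, OCCO
Why: Ketalisation masks the future C3 ketone so that only C7 can be enolised later.

**Step 9**
Reactants: 13
Product: 14 (2-ethyl-1,3-dioxolan-2-yl)acetaldehyde
Conditions: DIBAL‑H (1.05 equiv), toluene, −78 °C
Reagents that add atoms: none
Why: Partial ester reduction to the C5 aldehyde; the ketal is inert to hydride.

**Step 10**
Reactants: 15 (4R)-4-benzyl-1,3-oxazolidin-2-one; 16 (E)-but-2-enoyl chloride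
Product: 17 (4R)-4-benzyl-3-[(2E)-but-2-enoyl]-1,3-oxazolidin-2-one
Conditions: n‑BuLi, THF, −78 °C; then 16, −78 → 0 °C
Reagents that add atoms: 16, C/C=C/C(=O)Cl
Why: N‑Acylation of the lithiated Evans auxiliary.

**Step 11**
Reactants: 17; 14
Product: 18 (4R)-4-benzyl-3-[(2R,3S)-2-ethenyl-4-(2-ethyl-1,3-dioxolan-2-yl)-3-hydroxybutanoyl]-1,3-oxazolidin-2-one
Conditions: n‑Bu2BOTf, Et3N, CH2Cl2, −78 → 0 °C; 14, −78 → 0 °C; pH 7 buffer, MeOH, H2O2
Reagents that add atoms: 14, CCC1(CC=O)OCCO1
Why: Evans syn aldol of the dienol borinate, which reacts at Cα through a Zimmerman–Traxler chair anti to the benzyl group; because the imide C=O becomes C6′ and the vinyl group becomes C7/C8, this syn adduct is the required 5,6‑anti array (5S,6S).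

**Step 12**
Reactants: 18
Product: 19 (2S,3S)-2-ethenyl-4-(2-ethyl-1,3-dioxolan-2-yl)butane-1,3-diol
Conditions: LiBH4, MeOH (1 equiv), THF, 0 °C
Reagents that add atoms: none
Why: Reductive removal of the auxiliary turns the imide carbonyl into the C6‑CH2OH without epimerisation; 15 is recovered.

**Step 13**
Reactants: 19
Product: 20 2-{(2S,3S)-2-(TBSO)-3-[(TBSO)methyl]pent-4-en-1-yl}-2-ethyl-1,3-dioxolane
Conditions: TBSOTf (2.5 equiv), 2,6‑lutidine, CH2Cl2, −78 → 0 °C
Reagents that add atoms: TBSOTf, CC(C)(C)[Si](C)(C)OS(=O)(=O)C(F)(F)F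
Why: A single bis‑silylation protects both the primary and the hindered secondary OH; the buffered, cold conditions leave the dioxolane intact.

**Step 14**
Reactants: 20
Product: 21 (3S,4S)-4-(TBSO)-3-[(TBSO)methyl]-5-(2-ethyl-1,3-dioxolan-2-yl)pentan-2-one
Conditions: PdCl2 (10 mol %), Cu(OAc)2·H2O, O2 (1 atm), DMA–H2O 7:1, rt
Reagents that add atoms: water, O (O2 is the terminal oxidant)
Why: Tsuji–Wacker oxidation of the only alkene is Markovnikov and gives the C7 methyl ketone; the acetate co‑oxidant keeps the medium mild enough for the TBS ethers, the ketal and C6.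

**Step 15**
Reactants: 21; 22 formaldehyde
Product: 23 (4S,5S)-5-(TBSO)-4-[(TBSO)methyl]-6-(2-ethyl-1,3-dioxolan-2-yl)-1-hydroxyhexan-3-one
Conditions: LDA, THF, −78 °C; monomeric CH2O (THF solution), −78 °C; AcOH quench
Reagents that add atoms: 22, C=O
Why: Kinetic deprotonation takes the CH3 and not the hindered C6‑H, so this enolate has no β‑leaving group; a crossed aldol with formaldehyde then adds C8′.

**Step 16**
Reactants: 23
Product: 24 (4S,5S)-1,5-bis(TBSO)-4-[(TBSO)methyl]-6-(2-ethyl-1,3-dioxolan-2-yl)hexan-3-one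
Conditions: TBSCl, imidazole, CH2Cl2, 0 °C → rt
Reagents that add atoms: TBSCl, CC(C)(C)[Si](C)(C)Cl
Why: Silylation caps the dehydration‑prone β‑hydroxy ketone with a weakly Lewis‑basic group that is a poor leaving group.

### Union and endgame

**Step 17**
Reactants: 24; 10
Product: 25 (5S,6S,8R,9S,10Z,12S,13Z)-5-(TBSO)-6,8-bis[(TBSO)methyl]-3,3-(ethylenedioxy)-9-hydroxy-10,12-dimethylpentadeca-10,13-dien-7-one
Conditions: c‑Hex2BCl, Et3N, Et2O, −78 → 0 °C; 10 (1.3 equiv), −78 → −20 °C; MeOH, pH 7 buffer, H2O2, 0 °C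
Reagents that add atoms: 10, C/C=C\[C@H](C)/C=C(/C)C=O
Why: Paterson‑type anti boron aldol in which c‑Hex2BCl/Et3N gives the (E)‑enol borinate at the less hindered C8 and a chair transition state gives the 8,9‑anti relationship; A(1,3) strain holds C6‑H in the enolate plane, so the aldehyde attacks the face flanked by the small CH2OTBS group and away from the C5 branch, giving 8R,9S.

**Step 18**
Reactants: 25
Product: 26 (5S,6S,8R,9S,10Z,12S,13Z)-5-(TBSO)-6,8-bis[(TBSO)methyl]-9-hydroxy-10,12-dimethylpentadeca-10,13-diene-3,7-dione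
Conditions: PPTS, acetone–H2O 10:1, 45 °C
Reagents that add atoms: water, O
Why: Mild ketal hydrolysis is done before the acid‑labile oxirane exists; the TBS ethers and the allylic alcohol tolerate PPTS.

**Step 19**
Reactants: 26
Product: 27 (5S,6S,8R,9S)-5-(TBSO)-6,8-bis[(TBSO)methyl]-9-hydroxy-9-{(2R,3S)-2-methyl-3-[(2S,3Z)-pent-3-en-2-yl]oxiran-2-yl}nonane-3,7-dione
Conditions: m‑CPBA (1.1 equiv), NaHCO3, CH2Cl2, −20 → 0 °C
Reagents that add atoms: m‑CPBA, O=C(OO)c1cccc(Cl)c1
Why: Henbest hydroxyl‑directed epoxidation in which A(1,3) strain in the Z‑alkene puts C9‑H in the alkene plane, so the only free OH delivers the peracid to one face (threo) while C8 blocks the other; syn addition to the 10Z alkene gives 10R,11S, and the directed trisubstituted alkene reacts faster than the 13Z alkene.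

**Step 20**
Reactants: 27
Product: 28 myriaporone 4, (5S,6S,8R,9S)-5,9-dihydroxy-6,8-bis(hydroxymethyl)-9-{(2R,3S)-2-methyl-3-[(2S,3Z)-pent-3-en-2-yl]oxiran-2-yl}nonane-3,7-dione
Conditions: HF·pyridine, pyridine, THF, 0 °C → rt
Reagents that add atoms: none
Why: Buffered fluoride desilylation removes all three TBS groups without base (no retro‑aldol, no C6/C8 epimerisation) and without aqueous strong acid (the oxirane survives).

## Compound list

| No. | Name | SMILES | Role |
|---|---|---|---|
| 1 | methyl (2R)-3-hydroxy-2-methylpropanoate | COC(=O)[C@H](C)CO | starting material |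
| 2 | methyl (2R)-2-methyl-3-(triethylsilyloxy)propanoate | COC(=O)[C@H](C)CO[Si](CC)(CC)CC | intermediate |
| 3 | (2R)-2-methyl-3-(triethylsilyloxy)propanal | O=C[C@H](C)CO[Si](CC)(CC)CC | intermediate |
| 4 | ethyltriphenylphosphonium bromide | CC[P+](c1ccccc1)(c1ccccc1)c1ccccc1.[Br-] | starting material |
| 5 | triethyl{[(2S,3Z)-2-methylpent-3-en-1-yl]oxy}silane | C/C=C\[C@H](C)CO[Si](CC)(CC)CC | intermediate |
| 6 | (2S,3Z)-2-methylpent-3-enal | C/C=C\[C@H](C)C=O | intermediate |
| 7 | ethyl 2-[bis(2,2,2-trifluoroethoxy)phosphoryl]propanoate | CCOC(=O)C(C)P(=O)(OCC(F)(F)F)OCC(F)(F)F | starting material |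
| 8 | ethyl (2Z,4S,5Z)-2,4-dimethylhepta-2,5-dienoate | C/C=C\[C@H](C)/C=C(/C)C(=O)OCC | intermediate |
| 9 | (2Z,4S,5Z)-2,4-dimethylhepta-2,5-dien-1-ol | C/C=C\[C@H](C)/C=C(/C)CO | intermediate |
| 10 | (2Z,4S,5Z)-2,4-dimethylhepta-2,5-dienal | C/C=C\[C@H](C)/C=C(/C)C=O | intermediate |
| 11 | methyl 3-oxopentanoate | CCC(=O)CC(=O)OC | starting material |
| 12 | ethane-1,2-diol | OCCO | starting material |
| 13 | methyl (2-ethyl-1,3-dioxolan-2-yl)acetate | CCC1(CC(=O)OC)OCCO1 | intermediate |
| 14 | (2-ethyl-1,3-dioxolan-2-yl)acetaldehyde | CCC1(CC=O)OCCO1 | intermediate |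
| 15 | (4R)-4-benzyl-1,3-oxazolidin-2-one | O=C1N[C@H](Cc2ccccc2)CO1 | starting material |
| 16 | (E)-but-2-enoyl chloride | C/C=C/C(=O)Cl | starting material |
| 17 | (4R)-4-benzyl-3-[(2E)-but-2-enoyl]-1,3-oxazolidin-2-one | C/C=C/C(=O)N1[C@H](Cc2ccccc2)COC1=O | intermediate |
| 18 | Evans adduct (2R,3S) | C=C[C@@H](C(=O)N1[C@H](Cc2ccccc2)COC1=O)[C@@H](O)CC1(CC)OCCO1 | intermediate |
| 19 | (2S,3S)-2-ethenyl-4-(2-ethyl-1,3-dioxolan-2-yl)butane-1,3-diol | C=C[C@@H](CO)[C@@H](O)CC1(CC)OCCO1 | intermediate |
| 20 | bis‑TBS ether of 19 | C=C[C@@H](CO[Si](C)(C)C(C)(C)C)[C@@H](O[Si](C)(C)C(C)(C)C)CC1(CC)OCCO1 | intermediate |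
| 21 | C1–C8 methyl ketone (3S,4S) | CC(=O)[C@@H](CO[Si](C)(C)C(C)(C)C)[C@@H](O[Si](C)(C)C(C)(C)C)CC1(CC)OCCO1 | intermediate |
| 22 | formaldehyde | C=O | starting material |
| 23 | β‑hydroxy ketone (4S,5S) | OCCC(=O)[C@@H](CO[Si](C)(C)C(C)(C)C)[C@@H](O[Si](C)(C)C(C)(C)C)CC1(CC)OCCO1 | intermediate |
| 24 | C1–C8 ketone, tris‑TBS (4S,5S) | CC(C)(C)[Si](C)(C)OCCC(=O)[C@@H](CO[Si](C)(C)C(C)(C)C)[C@@H](O[Si](C)(C)C(C)(C)C)CC1(CC)OCCO1 | intermediate |
| 25 | aldol adduct | C/C=C\[C@H](C)/C=C(/C)[C@@H](O)[C@@H](CO[Si](C)(C)C(C)(C)C)C(=O)[C@@H](CO[Si](C)(C)C(C)(C)C)[C@@H](O[Si](C)(C)C(C)(C)C)CC1(CC)OCCO1 | intermediate |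
| 26 | 3,7‑dione | C/C=C\[C@H](C)/C=C(/C)[C@@H](O)[C@@H](CO[Si](C)(C)C(C)(C)C)C(=O)[C@@H](CO[Si](C)(C)C(C)(C)C)[C@@H](O[Si](C)(C)C(C)(C)C)CC(=O)CC | intermediate |
| 27 | tris‑TBS myriaporone 4 | C/C=C\[C@H](C)[C@@H]1O[C@]1(C)[C@@H](O)[C@@H](CO[Si](C)(C)C(C)(C)C)C(=O)[C@@H](CO[Si](C)(C)C(C)(C)C)[C@@H](O[Si](C)(C)C(C)(C)C)CC(=O)CC | intermediate |
| 28 | myriaporone 4 | C/C=C\[C@H](C)[C@@H]1O[C@]1(C)[C@@H](O)[C@@H](CO)C(=O)[C@@H](CO)[C@@H](O)CC(=O)CC | target |

## Step count and main risks

Total steps: 20.

Longest linear sequence: 12 steps (Steps 8, 9 and 11–20). The dienal branch reaches the target in 11 steps (Steps 1–7 and 17–20).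

**Steps most likely to fail**

1. **Step 17 (boron aldol).**
   - Risks: the enol borinate carries a β‑OTBS group and could eliminate. Facial control by C6 rests on an A(1,3)/steric model rather than on a direct precedent. Enal 10 is hindered and prone to isomerisation.
   - Fallback: set C8/C9 by auxiliary control instead. Run an Evans syn aldol of the (4S)‑enantiomer of 17 with 10, so that the imide C=O becomes C8′ and the vinyl group becomes C7/C6. Then carry out a terminal‑alkene‑selective Wacker oxidation and hydroxymethylation. Finally, move the last C–C bond formation to C5–C6, using an anti aldol onto the simple aldehyde 14.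

2. **Step 15 (enolate hydroxymethylation).**
   - Risks: over‑addition of formaldehyde, dehydration to the vinyl ketone, or enolate equilibration toward C6 followed by loss of TBSO⁻.
   - Fallback: avoid enolate chemistry altogether. Ozonise 20 to the C7 aldehyde and add vinylmagnesium bromide. Hydroborate with 9‑BBN and oxidise, silylate the primary OH selectively, and oxidise C7‑OH to reach 24.

3. **Step 19 (directed epoxidation).**
   - Risks: the 10Z alkene is crowded on both sides, the 13Z alkene can compete, and the face selectivity depends entirely on substrate control.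
   - Fallback: install the oxirane before the coupling under reagent control. Sharpless asymmetric epoxidation of 9 with Ti(Oi‑Pr)4, D‑(−)‑DET and TBHP gives the (2R,3S)‑epoxy alcohol and touches only the allylic alkene. Oxidise this to the epoxy aldehyde and use it as the aldol acceptor. Ketone 24 would then have to override any facial bias of the epoxy aldehyde.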